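The runs were computed with made-up constants.

The target in the flask is what I want at 15 d, and I bracket it from above and from below before any result.

| flask | substrate | reagent | free catalyst | remark | time |
|---|---|---|---|---|---|
| zeta | 0.27 M | 0.24 M | 6.5 mM | run made earlier |  |
| flask | 0.27 M | 0.486 M | 6.5 mM |  | 15 d |

zeta run (percent of the substrate charged)

| time / h | target / % |
|---|---|
| 5.00 | 45 |
| 12.0 | 76 |
| 25.0 | 90 |
| 40.0 | 88 |

(each reading ± 2 percentage points)

1. why nothing more happens at 15 d, or that something still does (all of the substrate has reacted / forward and back rates have come level / it is still moving / the reagent has run out first / no working catalyst is left)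
2. amount of target at 15 d, in percent of the substrate charged
3. amount of target if the flask were left three thousand times as long, in percent of the substrate charged

- the reaction counts as stopped when no species that holds the substrate changes by six tenths of a point or more over the second half of the time

1. Ceiling. The last zeta readings are 90% and 88%, with a scatter of 2 percentage points, and the reagent charge there is 88.9% of the substrate charge. So I read one target per reagent, with reagent as the limiting reagent in zeta. For the flask, the ceiling C, the smaller of 1 and reagent charge over substrate charge, is 100%.

2. Crude floor. If extra reagent does no harm, the flask reaches at least the zeta plateau, about 89.0%.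

3. Tighter floor. I take the first zeta reading as first order in substrate, which reads as a rate constant k of 0.120 h⁻¹, with the scatter of that reading. The zeta readings still rise from 12.0 h to 25.0 h, so I credit the flask with that working time and no more. The floor becomes 95.0%.

4. Commitment. I expect the substrate to be used up, with target between floor and ceiling.

5. Forecast. It gives all of the substrate has reacted, 99% at 15 d and 99% for the long wait, reasoning “so substrate is limiting”. Its figure stands above my floor and below my ceiling.

The flask gives 100% of target at 15 d and 100% after the long wait, with the verdict all of the substrate has reacted, which stands level with C at 100%.

    substrate + free catalyst ⇌ catalyst intermediate A (K = 120 M⁻¹, k = 100 M⁻¹ h⁻¹)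
    catalyst intermediate A → catalyst intermediate B (k = 180 h⁻¹)
    catalyst intermediate C → by-product + catalyst intermediate D (k = 310 h⁻¹)
    reagent + catalyst intermediate B ⇌ catalyst intermediate C (K = 0.400 M⁻¹, k = 43.0 M⁻¹ h⁻¹)
    catalyst intermediate D → free catalyst + target (k = 28.0 h⁻¹)

The slowest mode of the flask at 15.0 d has a half-life of 1.07 h, far shorter than the 15 d allowed, and substrate in the flask is down to 0.0362% by 0.750 d. The neighbour flask charged with 1.1 M of substrate has C = 44.2%, and at 15.0 d it holds 44.2% of target, with reagent at 0% of its charge.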